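**Retrosynthetic overview**
1. Numbering: ring C1 (C=O), C2=C3, C4 (OMe), C5, C6 (quaternary); side chain C7 (CHMe), C8 (ArCHOH). The plan rests on the array C1(=O)–C6–C7–C8(–O). Quaternary C6 of the cyclohexenone ring lies between the C1 carbonyl and C7, and C7 is α to the C8 oxygen. C6 is therefore the β-carbon of a C6=C7–C8(=O)Ar enone, and C1 is an acyl radical tied to it through C2–C5.
2. Endgame (no ring formed): target ⇐ selenoxide elimination (C2=C3) ⇐ Felkin–Anh reduction at C8 ⇐ C1 silyl enol ether ⇐ 1,4-diketone. The enol ether first shields C1 from hydride and then carries the dehydrogenation.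
3. Key disconnection C1–C6: the only ring (cyclohexanone C1–C6) is closed by 6-exo cyclisation of the acyl radical from an open-chain phenyl selenoester.
4. Selenoester ⇐ tetrasubstituted aryl enone ⇐ ynone (allylcopper addition at C6, MeI capture at C7) ⇐ terminal alkyne + 3,4,5-trimethoxybenzoyl chloride (C7–C8).
5. C4 ⇐ (S)-terminal epoxide from a hydrolytic kinetic resolution, opened at C5 by acetylide (C5–C6).

Key step: step 11

Remarks on the chemistry
- The tetrasubstituted enone and all compounds derived from it up to the acyl radical are drawn as the (Z)-alkene expected from step 7. Any (E)-isomer would be carried along, because both converge at the planar C7 radical.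
- C6=C7 is deliberately not made by olefination of a C6 ketone. Such a ketone would be β-methoxy and β,γ-unsaturated, so base would cause elimination and alkene migration. Stabilised α-branched phosphonates also rarely condense with dialkyl ketones.
- C1 travels as a silyl ether, because a C1 ester would lactonise onto the free C4 hydroxyl before O-methylation.

**Step 1**
Reactants: 1 pent-4-en-1-ol
Product: 2 tert-butyldimethyl(pent-4-en-1-yloxy)silane
Conditions: TBSCl, imidazole, CH2Cl2, 0 °C → rt
Reagents that add atoms: tert-butyldimethylsilyl chloride, CC(C)(C)[Si](C)(C)Cl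
Why: Standard silylation of a primary alcohol, so that C1 carries no electrophilic carboxyl group while the C4 alkoxide is generated later.

**Step 2**
Reactants: 2 tert-butyldimethyl(pent-4-en-1-yloxy)silane
Product: 3 rac-tert-butyldimethyl[3-(oxiran-2-yl)propoxy]silane
Conditions: mCPBA, CH2Cl2, 0 °C → rt
Reagents that add atoms: 3-chloroperoxybenzoic acid, OOC(=O)c1cccc(Cl)c1
Why: Prilezhaev epoxidation of the only alkene gives the racemic terminal epoxide needed for the resolution.

**Step 3**
Reactants: 3 rac-tert-butyldimethyl[3-(oxiran-2-yl)propoxy]silane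
Product: 4 (S)-tert-butyldimethyl[3-(oxiran-2-yl)propoxy]silane
Conditions: (S,S)-(salen)Co(OAc) [salen = N,N'-bis(3,5-di-tert-butylsalicylidene)cyclohexane-1,2-diaminate] (0.5 mol %), H2O (0.55 equiv), THF, 0 °C → rt
Reagents that add atoms: none
Why: Jacobsen hydrolytic kinetic resolution, in which the (S,S)-cobalt salen catalyst hydrolyses the (R)-epoxide selectively and leaves the (S)-epoxide, fixing C4 for the whole route.

**Step 4**
Reactants: 4 (S)-tert-butyldimethyl[3-(oxiran-2-yl)propoxy]silane; 5 lithium acetylide–ethylenediamine complex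
Product: 6 (S)-7-[(tert-butyldimethylsilyl)oxy]hept-1-yn-4-ol
Conditions: LiC≡CH·H2NCH2CH2NH2, DMSO, 0 °C → rt; H2O
Reagents that add atoms: none
Why: SN2 opening of the terminal epoxide at the unsubstituted C5 forms C5–C6 and does not touch the C4–O bond, so the configuration is retained.

**Step 5**
Reactants: 6 (S)-7-[(tert-butyldimethylsilyl)oxy]hept-1-yn-4-ol
Product: 7 (S)-tert-butyl[(4-methoxyhept-6-yn-1-yl)oxy]dimethylsilane
Conditions: NaH (1.1 equiv), MeI, THF, 0 °C → rt
Reagents that add atoms: methyl iodide, CI
Why: Williamson etherification of the C4 alkoxide, with only a slight excess of NaH and MeI present from the start so that the alkyne C–H and the remote silyl ether stay out of play and the stereocentre is not involved.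

**Step 6**
Reactants: 7 (S)-tert-butyl[(4-methoxyhept-6-yn-1-yl)oxy]dimethylsilane; 8 3,4,5-trimethoxybenzoyl chloride
Product: 9 (S)-8-[(tert-butyldimethylsilyl)oxy]-5-methoxy-1-(3,4,5-trimethoxyphenyl)oct-2-yn-1-one
Conditions: PdCl2(PPh3)2 (2 mol %), CuI (4 mol %), Et3N, THF, rt
Reagents that add atoms: none
Why: Acyl Sonogashira coupling of a terminal alkyne with an aroyl chloride forms C7–C8 and gives the ynone directly at the ketone oxidation level under mild amine base.

**Step 7**
Reactants: 9 (S)-8-[(tert-butyldimethylsilyl)oxy]-5-methoxy-1-(3,4,5-trimethoxyphenyl)oct-2-yn-1-one; 10 allylmagnesium bromide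
Product: 12 (2Z,5S)-3-allyl-8-[(tert-butyldimethylsilyl)oxy]-5-methoxy-2-methyl-1-(3,4,5-trimethoxyphenyl)oct-2-en-1-one, via bromomagnesium allenolate 11 (not isolated)
Conditions: CH2=CHCH2MgBr, CuBr·SMe2 (1:1), THF, −78 °C; 9; then MeI, DMPU, −78 → 0 °C; aq NH4Cl
Reagents that add atoms: methyl iodide, CI
Why: Tandem conjugate addition–enolate alkylation, in which the allylcopper reagent adds 1,4 to the ynone at C6 and allenolate 11 is C-methylated at C7 in the plane of the C6 substituents from the side of the slimmer allyl group, so the (Z)-enone should dominate although the geometry is not critical.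

**Step 8**
Reactants: 12 (2Z,5S)-3-allyl-8-[(tert-butyldimethylsilyl)oxy]-5-methoxy-2-methyl-1-(3,4,5-trimethoxyphenyl)oct-2-en-1-one
Product: 13 (2Z,5S)-3-allyl-8-hydroxy-5-methoxy-2-methyl-1-(3,4,5-trimethoxyphenyl)oct-2-en-1-one
Conditions: HF·pyridine, pyridine, THF, 0 °C → rt
Reagents that add atoms: none
Why: Fluoride cleavage of the primary silyl ether under buffered, non-basic conditions, chosen because the doubly allylic CH2 between the enone and the vinyl group would isomerise under basic fluoride.

**Step 9**
Reactants: 13 (2Z,5S)-3-allyl-8-hydroxy-5-methoxy-2-methyl-1-(3,4,5-trimethoxyphenyl)oct-2-en-1-one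
Product: 15 (4S,6Z)-6-allyl-4-methoxy-7-methyl-8-oxo-8-(3,4,5-trimethoxyphenyl)oct-6-enoic acid, via aldehyde 14 (not isolated)
Conditions: TEMPO (20 mol %), PhI(OAc)2 (2.2 equiv), MeCN–H2O, rt
Reagents that add atoms: water, O
Why: Oxoammonium (TEMPO/PhI(OAc)2) oxidation of the primary alcohol through aldehyde 14 and its hydrate to the acid near neutral pH, which leaves both alkenes, the enone and the aryl ethers alone.

**Step 10**
Reactants: 15 (4S,6Z)-6-allyl-4-methoxy-7-methyl-8-oxo-8-(3,4,5-trimethoxyphenyl)oct-6-enoic acid
Product: 16 Se-phenyl (4S,6Z)-6-allyl-4-methoxy-7-methyl-8-oxo-8-(3,4,5-trimethoxyphenyl)oct-6-eneselenoate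
Conditions: N-(phenylseleno)phthalimide, Bu3P, THF, 0 °C → rt
Reagents that add atoms: N-(phenylseleno)phthalimide, O=C1c2ccccc2C(=O)N1[Se]c1ccccc1
Why: Redox condensation in which Bu3P and the Se–N reagent turn the acid into an acyloxyphosphonium ion that phenylselenolate captures, a neutral route to acyl selenides that spares the hindered enone.

**Step 11**
Reactants: 16 Se-phenyl (4S,6Z)-6-allyl-4-methoxy-7-methyl-8-oxo-8-(3,4,5-trimethoxyphenyl)oct-6-eneselenoate
Product: 19 (2R,4S)-2-allyl-4-methoxy-2-[(2S)-1-oxo-1-(3,4,5-trimethoxyphenyl)propan-2-yl]cyclohexan-1-one, via acyl radical 17 (not isolated), via C7 radical 18 (not isolated)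
Conditions: Bu3SnH (1.3 equiv), AIBN (0.2 equiv), syringe pump, PhH (0.005 M), 80 °C; aq KF
Reagents that add atoms: none
Why: Bu3Sn• takes the PhSe group from 16; the nucleophilic acyl radical 17 adds to C6, the β-carbon of the electron-poor aryl enone, which forms C1–C6, and the tertiary, aroyl-stabilised C7 radical 18 then abstracts hydrogen from Bu3SnH and passes the chain on. The closest known reaction type is the tin hydride mediated cyclisation of acyl selenides onto β,β-disubstituted enones and enoates, and the cyclohexanone ring C1–C6 is closed in the 6-exo-trig mode. C6 is controlled by C4 through a chair transition state with the methoxy group and the bulky C7 terminus equatorial and the slimmer allyl group axial: the alternative chairs either place C7 with its methyl and aroyl groups axial or set an axial methoxy group 1,3-diaxial to the allyl group, so the methoxy group and the side chain should end up cis (6R in target numbering). C7 is controlled only by the conformation of 18: with the C1 and C8 carbonyl dipoles opposed (C1–C6–C7–C8 antiperiplanar) the axial allyl group covers one face and the stannane should deliver hydrogen to the other, which gives 7S; this is the weaker element, and since C7 is planar both alkene isomers of 16 converge. The step needs ring closure to outrun hydrogen transfer to 17 and loss of CO, which the polarity match, the slow decarbonylation of a primary-alkyl acyl radical and a low stationary stannane concentration secure. It also needs site selectivity: attack at C7 (7-endo) is polarity-mismatched, the allyl alkene is reachable by 17 only through an eight-membered ring, and 18 could engage it only in 4-exo or 5-endo fashion.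

**Step 12**
Reactants: 19 (2R,4S)-2-allyl-4-methoxy-2-[(2S)-1-oxo-1-(3,4,5-trimethoxyphenyl)propan-2-yl]cyclohexan-1-one
Product: 20 (2S)-2-{(1R,5S)-1-allyl-2-[(tert-butyldimethylsilyl)oxy]-5-methoxycyclohex-2-en-1-yl}-1-(3,4,5-trimethoxyphenyl)propan-1-one
Conditions: TBSOTf (1.2 equiv), Et3N, CH2Cl2, −78 → 0 °C
Reagents that add atoms: tert-butyldimethylsilyl triflate, CC(C)(C)[Si](C)(C)OS(=O)(=O)C(F)(F)F
Why: Soft enolisation (silyl triflate/amine), in which C1 can enolise only towards C2 because C6 is quaternary whereas the C8 ketone would have to lose the hindered C7–H next to C6, so only the ring ketone should be silylated and, with no free enolate present, C7 is not epimerised and no transannular aldol onto C8 can start.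

**Step 13**
Reactants: 20 (2S)-2-{(1R,5S)-1-allyl-2-[(tert-butyldimethylsilyl)oxy]-5-methoxycyclohex-2-en-1-yl}-1-(3,4,5-trimethoxyphenyl)propan-1-one
Product: 21 (1S,2S)-2-{(1R,5S)-1-allyl-2-[(tert-butyldimethylsilyl)oxy]-5-methoxycyclohex-2-en-1-yl}-1-(3,4,5-trimethoxyphenyl)propan-1-ol
Conditions: i-Bu2AlH, CH2Cl2, −78 °C; aq potassium sodium tartrate
Reagents that add atoms: none
Why: Felkin–Anh controlled hydride addition, in which quaternary C6 stands as the large group perpendicular to the C8 carbonyl and hydride passes the C7 hydrogen, so the 7S ketone should give the 8S (methyl/hydroxyl anti) alcohol while C1 is out of play as its silyl enol ether and the allyl group is inert to i-Bu2AlH at −78 °C.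

**Step 14**
Reactants: 21 (1S,2S)-2-{(1R,5S)-1-allyl-2-[(tert-butyldimethylsilyl)oxy]-5-methoxycyclohex-2-en-1-yl}-1-(3,4,5-trimethoxyphenyl)propan-1-ol
Product: 24 (4R,6R)-6-allyl-6-[(1S,2S)-1-hydroxy-1-(3,4,5-trimethoxyphenyl)propan-2-yl]-4-methoxycyclohex-2-en-1-one, via C2 phenylselenide 22 (not isolated), via selenoxide 23 (not isolated)
Conditions: PhSeCl (1.05 equiv), CH2Cl2, −78 °C; then pyridine, 30% H2O2, 0 °C → rt
Reagents that add atoms: none
Why: Electrophilic selenenylation of the silyl enol ether at C2 followed by oxidation and selenoxide syn-elimination towards C3 unveils the C1 ketone and the C2=C3 alkene in one flask without base, so C4, C6, C7 and C8 are untouched, and a dehydrosilylation with divalent palladium is avoided because the axial allyl group lies 1,3 to C2 and could be drawn into cycloalkenylation.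

**Compound list**
1 | pent-4-en-1-ol | C=CCCCO | starting material
2 | tert-butyldimethyl(pent-4-en-1-yloxy)silane | C=CCCCO[Si](C)(C)C(C)(C)C | intermediate
3 | rac-tert-butyldimethyl[3-(oxiran-2-yl)propoxy]silane | CC(C)(C)[Si](C)(C)OCCCC1CO1 | intermediate
4 | (S)-tert-butyldimethyl[3-(oxiran-2-yl)propoxy]silane | CC(C)(C)[Si](C)(C)OCCC[C@H]1CO1 | intermediate
5 | lithium acetylide–ethylenediamine complex | [Li]C#C.NCCN | starting material
6 | (S)-7-[(tert-butyldimethylsilyl)oxy]hept-1-yn-4-ol | CC(C)(C)[Si](C)(C)OCCC[C@H](O)CC#C | intermediate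
7 | (S)-tert-butyl[(4-methoxyhept-6-yn-1-yl)oxy]dimethylsilane | CC(C)(C)[Si](C)(C)OCCC[C@H](OC)CC#C | intermediate
8 | 3,4,5-trimethoxybenzoyl chloride | COc1cc(C(=O)Cl)cc(OC)c1OC | starting material
9 | (S)-8-[(tert-butyldimethylsilyl)oxy]-5-methoxy-1-(3,4,5-trimethoxyphenyl)oct-2-yn-1-one | CC(C)(C)[Si](C)(C)OCCC[C@H](OC)CC#CC(=O)c1cc(OC)c(OC)c(OC)c1 | intermediate
10 | allylmagnesium bromide | C=CC[Mg]Br | starting material
11 | bromomagnesium allenolate from allyl addition to C6 of 9 (allene axis undefined) | CC(C)(C)[Si](C)(C)OCCC[C@H](OC)CC(CC=C)=C=C(O[Mg]Br)c1cc(OC)c(OC)c(OC)c1 | intermediate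
12 | (2Z,5S)-3-allyl-8-[(tert-butyldimethylsilyl)oxy]-5-methoxy-2-methyl-1-(3,4,5-trimethoxyphenyl)oct-2-en-1-one | CC(C)(C)[Si](C)(C)OCCC[C@H](OC)C/C(CC=C)=C(/C)C(=O)c1cc(OC)c(OC)c(OC)c1 | intermediate
13 | (2Z,5S)-3-allyl-8-hydroxy-5-methoxy-2-methyl-1-(3,4,5-trimethoxyphenyl)oct-2-en-1-one | OCCC[C@H](OC)C/C(CC=C)=C(/C)C(=O)c1cc(OC)c(OC)c(OC)c1 | intermediate
14 | (4S,6Z)-6-allyl-4-methoxy-7-methyl-8-oxo-8-(3,4,5-trimethoxyphenyl)oct-6-enal | O=CCC[C@H](OC)C/C(CC=C)=C(/C)C(=O)c1cc(OC)c(OC)c(OC)c1 | intermediate
15 | (4S,6Z)-6-allyl-4-methoxy-7-methyl-8-oxo-8-(3,4,5-trimethoxyphenyl)oct-6-enoic acid | OC(=O)CC[C@H](OC)C/C(CC=C)=C(/C)C(=O)c1cc(OC)c(OC)c(OC)c1 | intermediate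
16 | Se-phenyl (4S,6Z)-6-allyl-4-methoxy-7-methyl-8-oxo-8-(3,4,5-trimethoxyphenyl)oct-6-eneselenoate | O=C(CC[C@H](OC)C/C(CC=C)=C(/C)C(=O)c1cc(OC)c(OC)c(OC)c1)[Se]c1ccccc1 | intermediate
17 | C1 acyl radical derived from 16 | O=[C]CC[C@H](OC)C/C(CC=C)=C(/C)C(=O)c1cc(OC)c(OC)c(OC)c1 | intermediate
18 | cyclised C7 radical (ring closed, C6 set) | C=CC[C@]1([C](C)C(=O)c2cc(OC)c(OC)c(OC)c2)C[C@@H](OC)CCC1=O | intermediate
19 | (2R,4S)-2-allyl-4-methoxy-2-[(2S)-1-oxo-1-(3,4,5-trimethoxyphenyl)propan-2-yl]cyclohexan-1-one | C=CC[C@]1([C@H](C)C(=O)c2cc(OC)c(OC)c(OC)c2)C[C@@H](OC)CCC1=O | intermediate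
20 | (2S)-2-{(1R,5S)-1-allyl-2-[(tert-butyldimethylsilyl)oxy]-5-methoxycyclohex-2-en-1-yl}-1-(3,4,5-trimethoxyphenyl)propan-1-one | C=CC[C@]1([C@H](C)C(=O)c2cc(OC)c(OC)c(OC)c2)C[C@@H](OC)CC=C1O[Si](C)(C)C(C)(C)C | intermediate
21 | (1S,2S)-2-{(1R,5S)-1-allyl-2-[(tert-butyldimethylsilyl)oxy]-5-methoxycyclohex-2-en-1-yl}-1-(3,4,5-trimethoxyphenyl)propan-1-ol | C=CC[C@]1([C@H](C)[C@H](O)c2cc(OC)c(OC)c(OC)c2)C[C@@H](OC)CC=C1O[Si](C)(C)C(C)(C)C | intermediate
22 | C2-(phenylselanyl) ketone, the 2,3-dihydro target bearing SePh at C2 (C2 epimers) | C=CC[C@]1([C@H](C)[C@H](O)c2cc(OC)c(OC)c(OC)c2)C[C@@H](OC)CC([Se]c2ccccc2)C1=O | intermediate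
23 | selenoxide of 22 (C2 and Se undefined) | C=CC[C@]1([C@H](C)[C@H](O)c2cc(OC)c(OC)c(OC)c2)C[C@@H](OC)CC([Se](=O)c2ccccc2)C1=O | intermediate
24 | (4R,6R)-6-allyl-6-[(1S,2S)-1-hydroxy-1-(3,4,5-trimethoxyphenyl)propan-2-yl]-4-methoxycyclohex-2-en-1-one | C=CC[C@]1([C@H](C)[C@H](O)c2cc(OC)c(OC)c(OC)c2)C[C@@H](OC)C=CC1=O | target

**Step count**
Total steps: 14. Longest linear sequence: 14 (the route is linear; 5, 8 and 10 are bought).

**Steps most likely to fail**

Step 11 (key step).
- Risk: the acyl radical may be quenched by the stannane or lose CO before it reaches the fully substituted C6. Hydrogen transfer to the planar C7 radical may also show poor facial selectivity.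
- Fallback: the same C1–C6 bond is made by polar umpolung instead of a radical.
- Setting out from alcohol 13, the oxidation is stopped at aldehyde 14 (Dess–Martin periodinane, CH2Cl2), which is isolated.
- Aldehyde 14 is then submitted to an intramolecular Stetter reaction (aminoindanol-derived chiral triazolium salt, KN(SiMe3)2, toluene, rt).
- The Breslow intermediate adds to C6, and the internal proton transfer places hydrogen on C7 from the same face. A syn addition across the (Z)-alkene translates its geometry into the required 6R,7S relation, so C7 no longer depends on an external hydrogen donor.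
- The sequence comes back to the route at diketone 19 and makes no compound outside the list (F0).

Step 7.
- Risk: capture of allenolate 11 by MeI may be slow or unselective. Proton exchange with the product and O-methylation would leave material unsubstituted at C7.
- Fallback: the C7–methyl bond is made by cross-coupling instead of enolate alkylation.
- Setting out from ynone 9, the same allylcopper addition is run and allenolate 11 is quenched with I2 at −78 °C.
- This gives the α-iodoenone (2E,5S)-3-allyl-8-[(tert-butyldimethylsilyl)oxy]-2-iodo-5-methoxy-1-(3,4,5-trimethoxyphenyl)oct-2-en-1-one F1.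
- A Negishi coupling of F1 (MeZnCl, PdCl2(dppf), THF, rt) comes back to the route at enone 12.

Step 13.
- Risk: facial selectivity at C8 may erode if the hindered aryl ketone reacts through a non-Felkin rotamer. Loss of the enol silane during reduction or work-up would expose C1 to hydride.
- Fallback: catalyst control replaces substrate control.
- Setting out from 20, a Corey–Bakshi–Shibata reduction is run with the B-methyl oxazaborolidine (enantiomer chosen for the C8 configuration of 21) and catecholborane (toluene, −78 → −40 °C).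
- With the aryl group as the large substituent, the hand of the catalyst should decide the face of hydride delivery, which has to be the one that gives 8S. Catecholborane leaves the allyl group and the enol silane untouched, and the boron alkoxide cannot trigger silyl transfer.
- The sequence comes back to the route at 21 and makes no compound outside the list (F0).

**Further compounds**
F0 | step 11 | none | none
F1 | step 7 | (2E,5S)-3-allyl-8-[(tert-butyldimethylsilyl)oxy]-2-iodo-5-methoxy-1-(3,4,5-trimethoxyphenyl)oct-2-en-1-one | CC(C)(C)[Si](C)(C)OCCC[C@H](OC)C/C(CC=C)=C(/I)C(=O)c1cc(OC)c(OC)c(OC)c1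
F0 | step 13 | none | none
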